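## Analysis of the target

Target 20 is an isoflavan quinone. A chroman (aromatic ring A fused to the dihydropyran ring C, atoms O1, C2, C3, C4, C4a, C8a) carries at C3 a 2,3-dimethoxy-1,4-benzoquinone (ring B). Ring A is substituted everywhere except C5, with methoxy groups at C6 and C7 and a free phenol at C8 next to the ring oxygen. C3 is the only stereocenter and is S. It is a carbon flanked by two methylene groups (C2 and C4) and bears no heteroatom, so it must be set by C–C bond formation or by hydrogenation. The sensitive groups are the quinone (reducible, attacked by bases and nucleophiles at its vinylogous ester positions), the electron-rich C8 phenol (oxidisable) and the C3–H bond, which is allylic to the quinone. The synthesis is hard for three reasons: an isolated stereocenter, two contiguously tetra-oxygenated rings whose patterns must be exact, and a quinone that has to be revealed last beside a free phenol. The strategy rests on the C3–C4 unit: C3 bears ring B and is bonded to C4H2, which is bonded to C4a of ring A. C3–C4 can therefore come from a vinyl boron unit, with ring B migrating from boron to C3, ring A delivered to C4, and boron left on C3 as the handle for C2.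

## Retrosynthetic reasoning

**Quinone last (20 ⇒ 19 ⇒ 18).** No skeletal bond is cut first. The quinone of 20 is traced to hydroquinone 19 and then to the tribenzyl ether 18. A quinone would not survive the organolithium, borate, fluoride and phosphine chemistry needed earlier, whereas a fully etherified ring B is inert. The forward reaction has to remove three benzyl groups and oxidise only the para-dihydroxy ring while the C8 phenol stays.

**O1–C2 (18 ⇒ 17 ⇒ 16).** Ring C is opened at O1–C2. Cutting C8a–O1 instead would need an aryl C–O coupling at a crowded, electron-rich position. Cutting C4–C4a would need a Friedel–Crafts closure with no control of C3. The chosen cut leaves phenol-alcohol 17, and the forward reaction is a substitution at a primary carbon that does not touch C3. 17 comes from silyl ether 16, in which the C8a oxygen (silyl) is distinguished from the C8 oxygen (benzyl), so that O1 can be freed alone.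

**C2–C3 (16 ⇒ 15 ⇒ 14).** C2 is a one-carbon unit bearing oxygen. Cutting C2–C3 turns C3 into the boron-bearing carbon of the secondary benzylic boronate 14. The gain is that the stereocenter becomes a C–B centre, for which a catalytic enantioselective construction exists. The forward reaction must insert one carbon into the C–B bond with retention (giving 15) and then oxidise the new primary C–B bond.

**C3–ring B and C4–C4a (14 ⇒ 13 + 10; 13 ⇒ 12 + 11; 12 ⇒ 4).** Both aryl–alkyl bonds of 14 are cut at once. This leaves vinyl boronate 11 as the C3–C4 unit, aryllithium 12 (from bromide 4) as ring B, and aryl bromide 10 as ring A. These two bonds are the only links between three simple pieces, and the stereocenter is formed in the same event. The forward reaction must make borate 13, move ring B from boron to C3, bond ring A to C4, and select one face of the vinyl group.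

**Ring A partner (10 ⇒ 9 ⇒ 8 ⇒ 7 ⇒ 6 ⇒ 5).** The O–Si bond and then the C–Br bond of 10 are removed, giving phenol 8. Its hydroxyl is the only strong ortho director and its para position is blocked, so bromination should go to the required carbon. The phenol oxygen of 8 replaces the formyl carbon of aldehyde 6 through formate 7, and 6 is the benzyl ether of the commercial aldehyde 5. All four ring oxygens are thus in place from the start.

**Ring B partner (4 ⇒ 3 ⇒ 2 ⇒ 1).** Bromide 4 is traced to the symmetric dibenzyl ether 3, to hydroquinone 2 and to quinone 1. Because 3 has two equivalent free positions, the bromination has no regiochemical question. The ring returns to the quinone oxidation state by the same two oxygens at the end.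

## Alternatives that were turned down

**Alternative 1:** squarate ring expansion, with the quinone built last.
- Disconnection: the whole quinone ring is removed. Two of its carbons come from an alkyne on C3 of the 3-ethynylchroman A2, and four from dimethyl squarate A3.
- Forward key step: the lithium acetylide of A2 adds to A3 to give the alkynyl hydroxycyclobutenone A4. Heating A4 in toluene opens the four-membered ring to an alkynyl ketene. The ketene carbon bonds to the alkyne carbon that bears the chroman, and hydrogen transfer gives quinone A1. Acid then removes the methoxymethyl group.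
- For it: the dimethoxyquinone is formed with fixed regiochemistry and in its final oxidation state. Ring B needs no protecting groups and no oxidation beside the C8 phenol. On this point it is stronger than the chosen route, whose last step depends on chemoselective oxidation of 19.
- Against it: it does nothing for the stereocenter. A2 must already hold C3 in enantiopure form on a finished chroman. The alkyne has to be installed at a carbon that is at some stage α to a carbonyl group and β to the aryloxy oxygen, a position that epimerises and eliminates under basic alkyne-forming conditions. A separate asymmetric step and a long sequence precede the key step. The thermolysis also passes through a diradical next to the C3–H bond.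
- Comparison: the chosen route makes C3 and both aryl–carbon bonds in one catalytic step from three simple pieces. In place of built-in quinone regiochemistry it uses the symmetric ring B source 1, in which regiochemistry cannot go wrong.

**Alternative 2:** quinone–chromene cycloaddition through a temporary pterocarpan ring.
- Disconnection: C3–ring B and a temporary C4–O bond. Ring B enters as quinone 1 itself and ring A as the 2H-chromene A6.
- Forward key step: a stoichiometric titanium Lewis acid carrying a chiral tartrate-derived diol (tetravalent titanium) activates 1. The double bond of A6 attacks the unsubstituted quinone carbon, and the benzylic cation at C4 is captured by the neighbouring carbonyl oxygen. This gives the cis-fused pterocarpan phenol A5. Hydrogenolysis of the benzylic C4–O bond and of the benzyl ether would give 19, which is oxidised to 20.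
- For it: it is clearly the shortest route, with two steps after the key step and no protecting groups on ring B. On step count it beats the chosen route.
- Against it: the chiral promoter is stoichiometric. Alkoxyquinones and styrene-type alkenes partition between [2+2], [5+2] and [3+2] adducts with small changes in quinone substituents and titanium ligands. Enantioselection depends on one titanium chelate, and its geometry is uncertain for a quinone with two adjacent methoxy groups. The very electron-rich A6 is prone to Lewis-acid ionisation and oligomerisation.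
- Comparison: the chosen route is longer, but its stereo-determining step is catalytic and runs through closed-shell organometallic intermediates with no carbocation at C4.

**Alternative 3:** phenol–arylacrolein annulation with enantioselective protonation.
- Disconnection: C4–C4a and O1–C2, with C3 created by protonation. The pieces are phenol 8 and the 2-arylacrolein A8.
- Forward key step: a chiral primary amine–sulfonic acid salt converts A8 into an iminium ion. The ortho carbon of 8 adds to it (C4–C4a), the enamine is protonated enantioselectively at C3, and the phenol oxygen closes lactol A7 (O1–C2). Deoxygenation of A7 would give 18.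
- For it: it is metal-free and uses 8 without bromination or silylation, so the ring A branch is two steps shorter. In bond economy it equals the chosen route.
- Against it: the new stereocenter is α to a masked aldehyde and carries an aryl group. It is labile under the same amine/acid conditions that create it, and again in the lactol reduction, which passes through an oxocarbenium ion that can lose the C3 proton. Carbon attack by 8 competes with oxa-Michael addition. Enantioselective protonation with a phenol as the carbon nucleophile has narrow precedent.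
- Comparison: the chosen route fixes C3 as a C–B stereocenter, which has no epimerisation pathway and is carried on by stereoretentive migrations.

Key step: step 8

Remark 1: quinone 1 and aldehyde 5 are treated as purchasable compounds.

Remark 2: the (Rp,Rp) antipode of the ferrocenyl bisphosphine MandyPhos (C52H50FeN2P2) is assumed to lead to (S)-14. If the sense of induction is the opposite, the (Sp,Sp) antipode is used with nothing else changed.

## Route

Step 1
Reactants: 1 2,3-dimethoxy-1,4-benzoquinone
Product: 2 2,3-dimethoxybenzene-1,4-diol
Conditions: Na2S2O4, H2O/EtOAc, rt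
Reagents that add atoms: none
Why: Dithionite reduction of a quinone to its hydroquinone; the two-phase medium moves the product into the organic layer and limits re-oxidation by air.

Step 2
Reactants: 2 2,3-dimethoxybenzene-1,4-diol
Product: 3 1,4-bis(benzyloxy)-2,3-dimethoxybenzene
Conditions: BnBr, K2CO3, DMF, 60 °C, N2
Reagents that add atoms: benzyl bromide, BrCc1ccccc1
Why: Williamson ether synthesis on both phenoxide oxygens; benzyl ethers survive the organolithium, palladium, fluoride and phosphine steps and leave together with the ring A benzyl group at the end.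

Step 3
Reactants: 3 1,4-bis(benzyloxy)-2,3-dimethoxybenzene
Product: 4 1,4-bis(benzyloxy)-5-bromo-2,3-dimethoxybenzene
Conditions: NBS (1.0 equiv), MeCN, 0 °C → rt
Reagents that add atoms: N-bromosuccinimide, O=C1CCC(=O)N1Br
Why: Electrophilic aromatic bromination; the two free positions are equivalent by symmetry, so only one monobromide can form, and the first bromine slows a second substitution.

Step 4
Reactants: 5 2-hydroxy-3,4-dimethoxybenzaldehyde
Product: 6 2-(benzyloxy)-3,4-dimethoxybenzaldehyde
Conditions: BnBr, K2CO3, DMF, 60 °C
Reagents that add atoms: benzyl bromide, BrCc1ccccc1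
Why: Williamson etherification of the ortho-hydroxy aldehyde; this benzyl group becomes the protecting group of the C8 phenol.

Step 5
Reactants: 6 2-(benzyloxy)-3,4-dimethoxybenzaldehyde
Product: 8 2-(benzyloxy)-3,4-dimethoxyphenol, via aryl formate 7 (not isolated)
Conditions: mCPBA, CH2Cl2, 0 °C → rt; then K2CO3 (cat.), MeOH, rt
Reagents that add atoms: 3-chloroperoxybenzoic acid (mCPBA), OOC(=O)c1cccc(Cl)c1
Why: Baeyer–Villiger oxidation of an electron-rich benzaldehyde (Dakin-type oxidation): the aryl group migrates in the Criegee intermediate to give formate 7, which methanol transesterifies to the phenol; the formyl carbon is thereby replaced by the future O1.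

Step 6
Reactants: 8 2-(benzyloxy)-3,4-dimethoxyphenol
Product: 9 2-(benzyloxy)-6-bromo-3,4-dimethoxyphenol
Conditions: NBS, i-Pr2NH (10 mol%), CH2Cl2, −78 → 0 °C
Reagents that add atoms: N-bromosuccinimide, O=C1CCC(=O)N1Br
Why: Hydroxyl-directed electrophilic bromination: the para position is blocked by methoxy and C6 is the only open ortho position; the secondary amine forms an N-bromoamine that is hydrogen-bonded to the phenol, which should favour ortho delivery over attack at C5, a position activated only by ether groups.

Step 7
Reactants: 9 2-(benzyloxy)-6-bromo-3,4-dimethoxyphenol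
Product: 10 [2-(benzyloxy)-6-bromo-3,4-dimethoxyphenoxy](tert-butyl)dimethylsilane
Conditions: TBSCl, imidazole, DMF, rt
Reagents that add atoms: tert-butyldimethylsilyl chloride, CC(C)(C)[Si](C)(C)Cl
Why: Silylation of the phenol; the silyl ether removes the acidic OH that would quench the borate complex and is orthogonal to the benzyl ethers, so that O1 can later be freed alone.

Step 8
Reactants: 4 1,4-bis(benzyloxy)-5-bromo-2,3-dimethoxybenzene; 11 4,4,5,5-tetramethyl-2-vinyl-1,3,2-dioxaborolane; 10 [2-(benzyloxy)-6-bromo-3,4-dimethoxyphenoxy](tert-butyl)dimethylsilane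
Product: 14 2-[(1S)-1-[2,5-bis(benzyloxy)-3,4-dimethoxyphenyl]-2-[3-(benzyloxy)-2-(tert-butyldimethylsilyloxy)-4,5-dimethoxyphenyl]ethyl]-4,4,5,5-tetramethyl-1,3,2-dioxaborolane, via ring B aryllithium 12 (not isolated), via lithium aryl(vinyl)borate 13 (not isolated)
Conditions: 4, n-BuLi, THF, −78 °C; 11, −78 °C → rt; evaporate; then 10, Pd(OAc)2 (2 mol%), (Rp,Rp)-MandyPhos C52H50FeN2P2 (2.4 mol%), NaOTf, THF, 60 °C
Reagents that add atoms: none
Why: Lithium–bromine exchange converts 4 into aryllithium 12, which adds to the vacant boron orbital of 11 to give the four-coordinate borate 13. Oxidative addition of 10 to zerovalent palladium carrying MandyPhos (C52H50FeN2P2), followed by removal of bromide as NaBr by NaOTf, gives a cationic divalent arylpalladium species that binds the vinyl group of 13. This π-activation induces a 1,2-shift of ring B from boron to the α-carbon (C3), anti to the metal, while the β-carbon (C4) becomes bonded to palladium; reductive elimination then forms C4–C4a and releases 14 and zerovalent palladium. The closest known reaction type is the palladium-catalysed enantioselective conjunctive cross-coupling of aryl(vinyl)boronate complexes with aryl halides in the presence of a triflate salt. No ring is closed in this step. The only new stereocenter, C3, is set by the enantioface of the vinyl group that the chiral bisphosphine–palladium fragment selects, and the anti migration translates that choice into the (S) configuration at the C–B carbon. The step needs the metallate shift to outrun direct transmetallation of 13 (biaryl or styrene formation) and β-hydride elimination from the alkylpalladium intermediate; the non-migrating pinacolate ligand, the high migratory aptitude of the electron-rich ring B, the halide-free cationic palladium centre and the fast reductive elimination enforced by the ferrocenyl bisphosphine should secure this. Both aryl groups carry one ortho substituent, which is the reason for 60 °C and a small excess of 13.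

Step 9
Reactants: 14 2-[(1S)-1-[2,5-bis(benzyloxy)-3,4-dimethoxyphenyl]-2-[3-(benzyloxy)-2-(tert-butyldimethylsilyloxy)-4,5-dimethoxyphenyl]ethyl]-4,4,5,5-tetramethyl-1,3,2-dioxaborolane
Product: 16 (2S)-2-[2,5-bis(benzyloxy)-3,4-dimethoxyphenyl]-3-[3-(benzyloxy)-2-(tert-butyldimethylsilyloxy)-4,5-dimethoxyphenyl]propan-1-ol, via homologated primary boronate 15 (not isolated)
Conditions: BrCH2Cl, n-BuLi, THF, −78 °C → rt; then NaBO3·4H2O, THF/H2O, rt
Reagents that add atoms: bromochloromethane, ClCBr; sodium perborate (NaBO3·4H2O), [Na+].[Na+].O[B-]1(O)OO[B-](O)(O)OO1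
Why: Matteson homologation: chloromethyllithium, made in the flask by lithium–bromine exchange, adds to boron and the secondary benzylic carbon C3 migrates with retention as chloride leaves, which attaches C2 without disturbing the stereocenter; perborate then oxidises the primary C–B bond to C–OH under conditions mild enough for the aryl silyl ether, and any silyl loss here is harmless because step 10 removes that group.

Step 10
Reactants: 16 (2S)-2-[2,5-bis(benzyloxy)-3,4-dimethoxyphenyl]-3-[3-(benzyloxy)-2-(tert-butyldimethylsilyloxy)-4,5-dimethoxyphenyl]propan-1-ol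
Product: 17 2-(benzyloxy)-6-[(2S)-2-[2,5-bis(benzyloxy)-3,4-dimethoxyphenyl]-3-hydroxypropyl]-3,4-dimethoxyphenol
Conditions: TBAF, AcOH, THF, 0 °C → rt
Reagents that add atoms: none
Why: Fluoride-induced desilylation of the aryl silyl ether; the acetic acid buffer keeps the electron-rich phenol from standing as its free anion.

Step 11
Reactants: 17 2-(benzyloxy)-6-[(2S)-2-[2,5-bis(benzyloxy)-3,4-dimethoxyphenyl]-3-hydroxypropyl]-3,4-dimethoxyphenol
Product: 18 (3S)-8-(benzyloxy)-3-[2,5-bis(benzyloxy)-3,4-dimethoxyphenyl]-6,7-dimethoxychroman
Conditions: PPh3, DIAD, THF, 0 °C → rt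
Reagents that add atoms: none
Why: Intramolecular Mitsunobu etherification: the phenol, the only acidic OH, attacks the activated primary carbinol C2 in a 6-exo-tet closure of O1–C2; C3 is not a reacting centre and keeps its configuration.

Step 12
Reactants: 18 (3S)-8-(benzyloxy)-3-[2,5-bis(benzyloxy)-3,4-dimethoxyphenyl]-6,7-dimethoxychroman
Product: 20 5-[(3S)-8-hydroxy-6,7-dimethoxychroman-3-yl]-2,3-dimethoxy-1,4-benzoquinone, via hydroquinone 19 (not isolated)
Conditions: H2 (1 atm), Pd/C, EtOAc/MeOH, rt; filter under N2; then FeCl3·6H2O (2.2 equiv), MeCN/H2O, 0 °C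
Reagents that add atoms: none
Why: Hydrogenolysis cleaves the three aryl benzyl ethers to give hydroquinone 19; FeCl3 then oxidises the para-dihydroxy ring in two one-electron steps to the quinone, the isolated C8 phenol being much harder to oxidise, and no base is present that could epimerise C3.

## Compound list

1 | 2,3-dimethoxy-1,4-benzoquinone | COC1=C(OC)C(=O)C=CC1=O | starting material
2 | 2,3-dimethoxybenzene-1,4-diol | COc1c(O)ccc(O)c1OC | intermediate
3 | 1,4-bis(benzyloxy)-2,3-dimethoxybenzene | COc1c(OCc2ccccc2)ccc(OCc2ccccc2)c1OC | intermediate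
4 | 1,4-bis(benzyloxy)-5-bromo-2,3-dimethoxybenzene (ring B bromide) | Brc1cc(OCc2ccccc2)c(OC)c(OC)c1OCc1ccccc1 | intermediate
5 | 2-hydroxy-3,4-dimethoxybenzaldehyde | COc1ccc(C=O)c(O)c1OC | starting material
6 | 2-(benzyloxy)-3,4-dimethoxybenzaldehyde | COc1ccc(C=O)c(OCc2ccccc2)c1OC | intermediate
7 | 2-(benzyloxy)-3,4-dimethoxyphenyl formate | COc1ccc(OC=O)c(OCc2ccccc2)c1OC | intermediate
8 | 2-(benzyloxy)-3,4-dimethoxyphenol | COc1ccc(O)c(OCc2ccccc2)c1OC | intermediate
9 | 2-(benzyloxy)-6-bromo-3,4-dimethoxyphenol | COc1cc(Br)c(O)c(OCc2ccccc2)c1OC | intermediate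
10 | [2-(benzyloxy)-6-bromo-3,4-dimethoxyphenoxy](tert-butyl)dimethylsilane (ring A bromide) | Brc1cc(OC)c(OC)c(OCc2ccccc2)c1O[Si](C)(C)C(C)(C)C | intermediate
11 | 4,4,5,5-tetramethyl-2-vinyl-1,3,2-dioxaborolane (vinylboronic acid pinacol ester) | C=CB1OC(C)(C)C(C)(C)O1 | starting material
12 | [2,5-bis(benzyloxy)-3,4-dimethoxyphenyl]lithium | [Li]c1cc(OCc2ccccc2)c(OC)c(OC)c1OCc1ccccc1 | intermediate
13 | lithium [2,5-bis(benzyloxy)-3,4-dimethoxyphenyl](pinacolato)vinylborate | [Li+].C=C[B-]1(OC(C)(C)C(C)(C)O1)c1cc(OCc2ccccc2)c(OC)c(OC)c1OCc1ccccc1 | intermediate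
14 | 2-[(1S)-1-[2,5-bis(benzyloxy)-3,4-dimethoxyphenyl]-2-[3-(benzyloxy)-2-(tert-butyldimethylsilyloxy)-4,5-dimethoxyphenyl]ethyl]-4,4,5,5-tetramethyl-1,3,2-dioxaborolane | CC1(C)OB(OC1(C)C)[C@@H](Cc1cc(OC)c(OC)c(OCc2ccccc2)c1O[Si](C)(C)C(C)(C)C)c1cc(OCc2ccccc2)c(OC)c(OC)c1OCc1ccccc1 | intermediate
15 | 2-[(2S)-2-[2,5-bis(benzyloxy)-3,4-dimethoxyphenyl]-3-[3-(benzyloxy)-2-(tert-butyldimethylsilyloxy)-4,5-dimethoxyphenyl]propyl]-4,4,5,5-tetramethyl-1,3,2-dioxaborolane | CC1(C)OB(OC1(C)C)C[C@@H](Cc1cc(OC)c(OC)c(OCc2ccccc2)c1O[Si](C)(C)C(C)(C)C)c1cc(OCc2ccccc2)c(OC)c(OC)c1OCc1ccccc1 | intermediate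
16 | (2S)-2-[2,5-bis(benzyloxy)-3,4-dimethoxyphenyl]-3-[3-(benzyloxy)-2-(tert-butyldimethylsilyloxy)-4,5-dimethoxyphenyl]propan-1-ol | OC[C@@H](Cc1cc(OC)c(OC)c(OCc2ccccc2)c1O[Si](C)(C)C(C)(C)C)c1cc(OCc2ccccc2)c(OC)c(OC)c1OCc1ccccc1 | intermediate
17 | 2-(benzyloxy)-6-[(2S)-2-[2,5-bis(benzyloxy)-3,4-dimethoxyphenyl]-3-hydroxypropyl]-3,4-dimethoxyphenol | OC[C@@H](Cc1cc(OC)c(OC)c(OCc2ccccc2)c1O)c1cc(OCc2ccccc2)c(OC)c(OC)c1OCc1ccccc1 | intermediate
18 | (3S)-8-(benzyloxy)-3-[2,5-bis(benzyloxy)-3,4-dimethoxyphenyl]-6,7-dimethoxychroman | COc1c(OC)c(OCc2ccccc2)c([C@H]3COc4c(cc(OC)c(OC)c4OCc5ccccc5)C3)cc1OCc1ccccc1 | intermediate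
19 | 2-[(3S)-8-hydroxy-6,7-dimethoxychroman-3-yl]-5,6-dimethoxybenzene-1,4-diol | COc1c(OC)c(O)c([C@H]2COc3c(cc(OC)c(OC)c3O)C2)cc1O | intermediate
20 | 5-[(3S)-8-hydroxy-6,7-dimethoxychroman-3-yl]-2,3-dimethoxy-1,4-benzoquinone (CNP0269725.1) | COC1=C(OC)C(=O)C([C@H]2COc3c(cc(OC)c(OC)c3O)C2)=CC1=O | target

## Step count and least certain steps

Total step count: 12. Longest linear sequence: 9 steps (from 5 to 20, steps 4 to 12). The ring B branch (steps 1 to 3) joins at step 8.

**Step 8 (key step).**
- What may go wrong: the palladium-bound ring A aryl is crowded by its ortho silyloxy group and its ring is electron-rich. Alkene binding may then be slow, so that direct transmetallation of 13 or its protodeboronation overtakes the metallate shift. Face selection may also be eroded because both aryl partners are ortho-substituted. Residual bromide can inhibit the cationic pathway.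
- Fallback: an auxiliary-controlled enolate alkylation, setting out from 4 and 8 and returning at 16.
- Ring B part: 4 is coupled with the Reformatsky reagent BrZnCH2CO2Et (Pd(dba)2, XPhos, THF, 60 °C) to give ethyl [2,5-bis(benzyloxy)-3,4-dimethoxyphenyl]acetate F1. LiOH gives the acid F2. t-BuCOCl, Et3N, LiCl and (S)-4-benzyl-oxazolidin-2-one give the imide F3.
- Ring A part: 8 is formylated at its only free ortho position (MgCl2, Et3N, paraformaldehyde, MeCN, reflux) to give salicylaldehyde F4. TBSCl/imidazole gives silyl ether F5, NaBH4 gives benzyl alcohol F6, and CBr4/PPh3 gives benzyl bromide F7.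
- Union: the sodium enolate of F3 (NaN(SiMe3)2, THF, −78 °C) is alkylated by F7 on the face opposite the auxiliary benzyl group to give imide F8. LiBH4 reduces F8 to 16. The route continues with step 10.

**Step 9.**
- What may go wrong: α-elimination of the chloromethyl carbenoid before it adds to the crowded secondary boronate, or incomplete migration. Oxidation of unhomologated boronate would then consume material.
- Fallback: C2 is introduced as a vinyl group, setting out from 14 and returning at 16. CH2=CHMgBr (excess, THF) forms the vinyl borate, which can be driven to completion with a stable nucleophile. I2 then NaOMe (MeOH, −78 °C → rt) effects the Zweifel olefination with retention to give alkene F9. OsO4 (cat.)/NaIO4/2,6-lutidine in dioxane/H2O cleaves it to aldehyde F10, which is not isolated but reduced at once with NaBH4 at 0 °C to limit epimerisation of the α-aryl aldehyde. This gives 16.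

**Step 6.**
- What may go wrong: competing bromination at C5 (para to the benzyloxy group, ortho to a methoxy group), or oxidation of the electron-rich phenol by the brominating agent.
- Fallback: directed ortho-metalation, setting out from 8 and returning at 9. MOMCl/i-Pr2NEt gives the methoxymethyl ether F11. n-BuLi (THF, 0 °C) lithiates the only position ortho to the acetal oxygen, and BrCF2CF2Br gives bromide F12. HCl in MeOH removes the acetal to give 9.

**Step 12.**
- What may go wrong: one-electron oxidation of the C8 phenol on ring A by trivalent iron in competition with the hydroquinone, leading to oxidative coupling or ring A oxidation.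
- Fallback: the oxidation is changed from a kinetic metal oxidant to a quinone–hydroquinone redox exchange, setting out from 19 and returning at 20. Crude 19 is stirred with 1,4-benzoquinone (2 equiv, CH2Cl2/MeOH, rt). The electron-rich hydroquinone ring is oxidised by equilibrium hydrogen transfer, and a monophenol cannot be oxidised by this reagent on thermodynamic grounds. No new compound is formed.

## Further compounds

F1 | step 8 | ethyl [2,5-bis(benzyloxy)-3,4-dimethoxyphenyl]acetate | CCOC(=O)Cc1cc(OCc2ccccc2)c(OC)c(OC)c1OCc1ccccc1
F2 | step 8 | [2,5-bis(benzyloxy)-3,4-dimethoxyphenyl]acetic acid | OC(=O)Cc1cc(OCc2ccccc2)c(OC)c(OC)c1OCc1ccccc1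
F3 | step 8 | (4S)-4-benzyl-3-{[2,5-bis(benzyloxy)-3,4-dimethoxyphenyl]acetyl}oxazolidin-2-one | O=C1OC[C@H](Cc2ccccc2)N1C(=O)Cc1cc(OCc2ccccc2)c(OC)c(OC)c1OCc1ccccc1
F4 | step 8 | 3-(benzyloxy)-2-hydroxy-4,5-dimethoxybenzaldehyde | O=Cc1cc(OC)c(OC)c(OCc2ccccc2)c1O
F5 | step 8 | 3-(benzyloxy)-2-(tert-butyldimethylsilyloxy)-4,5-dimethoxybenzaldehyde | O=Cc1cc(OC)c(OC)c(OCc2ccccc2)c1O[Si](C)(C)C(C)(C)C
F6 | step 8 | [3-(benzyloxy)-2-(tert-butyldimethylsilyloxy)-4,5-dimethoxyphenyl]methanol | OCc1cc(OC)c(OC)c(OCc2ccccc2)c1O[Si](C)(C)C(C)(C)C
F7 | step 8 | [2-(benzyloxy)-6-(bromomethyl)-3,4-dimethoxyphenoxy](tert-butyl)dimethylsilane | BrCc1cc(OC)c(OC)c(OCc2ccccc2)c1O[Si](C)(C)C(C)(C)C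
F8 | step 8 | (4S)-4-benzyl-3-[(2S)-2-[2,5-bis(benzyloxy)-3,4-dimethoxyphenyl]-3-[3-(benzyloxy)-2-(tert-butyldimethylsilyloxy)-4,5-dimethoxyphenyl]propanoyl]oxazolidin-2-one | O=C1OC[C@H](Cc2ccccc2)N1C(=O)[C@@H](Cc1cc(OC)c(OC)c(OCc2ccccc2)c1O[Si](C)(C)C(C)(C)C)c1cc(OCc2ccccc2)c(OC)c(OC)c1OCc1ccccc1
F9 | step 9 | (3R)-3-[2,5-bis(benzyloxy)-3,4-dimethoxyphenyl]-4-[3-(benzyloxy)-2-(tert-butyldimethylsilyloxy)-4,5-dimethoxyphenyl]but-1-ene | C=C[C@@H](Cc1cc(OC)c(OC)c(OCc2ccccc2)c1O[Si](C)(C)C(C)(C)C)c1cc(OCc2ccccc2)c(OC)c(OC)c1OCc1ccccc1
F10 | step 9 | (2S)-2-[2,5-bis(benzyloxy)-3,4-dimethoxyphenyl]-3-[3-(benzyloxy)-2-(tert-butyldimethylsilyloxy)-4,5-dimethoxyphenyl]propanal | O=C[C@@H](Cc1cc(OC)c(OC)c(OCc2ccccc2)c1O[Si](C)(C)C(C)(C)C)c1cc(OCc2ccccc2)c(OC)c(OC)c1OCc1ccccc1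
F11 | step 6 | 2-(benzyloxy)-3,4-dimethoxy-1-(methoxymethoxy)benzene | COCOc1ccc(OC)c(OC)c1OCc1ccccc1
F12 | step 6 | 3-(benzyloxy)-1-bromo-4,5-dimethoxy-2-(methoxymethoxy)benzene | COCOc1c(Br)cc(OC)c(OC)c1OCc1ccccc1
F0 | step 12 | none | none
A1 | alternative 1 | 5-[(3S)-6,7-dimethoxy-8-(methoxymethoxy)chroman-3-yl]-2,3-dimethoxy-1,4-benzoquinone | COC1=C(OC)C(=O)C([C@H]2COc3c(cc(OC)c(OC)c3OCOC)C2)=CC1=O
A2 | alternative 1 | (3S)-3-ethynyl-6,7-dimethoxy-8-(methoxymethoxy)chroman | C#C[C@H]1COc2c(cc(OC)c(OC)c2OCOC)C1
A3 | alternative 1 | dimethyl squarate (3,4-dimethoxycyclobut-3-ene-1,2-dione) | COC1=C(OC)C(=O)C1=O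
A4 | alternative 1 | 4-{[(3S)-6,7-dimethoxy-8-(methoxymethoxy)chroman-3-yl]ethynyl}-4-hydroxy-2,3-dimethoxycyclobut-2-en-1-one (carbinol carbon of either configuration) | COC1=C(OC)C(O)(C#C[C@H]2COc3c(cc(OC)c(OC)c3OCOC)C2)C1=O
A5 | alternative 2 | cis-fused 4-(benzyloxy)-2,3,9,10-tetramethoxy-6a,11a-dihydro-6H-benzofuro[3,2-c]chromen-8-ol (pterocarpan phenol) | COc1c(OC)c(O)cc2c1O[C@@H]1c3cc(OC)c(OC)c(OCc4ccccc4)c3OC[C@H]21
A6 | alternative 2 | 8-(benzyloxy)-6,7-dimethoxy-2H-chromene | C1=Cc2cc(OC)c(OC)c(OCc3ccccc3)c2OC1
A7 | alternative 3 | (3S)-8-(benzyloxy)-3-[2,5-bis(benzyloxy)-3,4-dimethoxyphenyl]-6,7-dimethoxychroman-2-ol (both anomers) | OC1Oc2c(cc(OC)c(OC)c2OCc2ccccc2)C[C@H]1c1cc(OCc2ccccc2)c(OC)c(OC)c1OCc1ccccc1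
A8 | alternative 3 | 2-[2,5-bis(benzyloxy)-3,4-dimethoxyphenyl]prop-2-enal | C=C(C=O)c1cc(OCc2ccccc2)c(OC)c(OC)c1OCc1ccccc1
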